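**Plan**

- Retrosynthesis: the phenol is masked as its methyl ether and the four C–Cl bonds (pyrrole C3, C4, C5 and oxazole C4) are removed first, leaving 5-(4-methoxyphenyl)-2-(1H-pyrrol-2-yl)oxazole.
- The pyrrole is then cut at C3–C4 and N1–C5. Because pyrrole C2 is bonded directly to oxazole C2, pyrrole N1, C2 and C3 correspond to the N, the C=N carbon and the methyl group of a 2-acetyloxazole oxime, and C4 and C5 to the two carbons of acetylene.
- The oxime goes back to the 2-acetyloxazole (cut at the oxazole C2–acyl bond), and the oxazole ring to 4-methoxybenzaldehyde and TosMIC (cut at C4–C5 and O1–C2).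
- Forward: the oxazole ring is made first (Van Leusen), C2 is acylated and the ketone oximated, the pyrrole ring is closed second (Trofimov annulation), and the pyrrolyl-oxazole is then chlorinated four times and O-demethylated.
- Stereochemistry: the target has no stereocentre; the oxime geometry and the relative configuration of a transient oxazoline are the only stereo-elements on the way and neither reaches the product.

Key step: step 4

Remark: the target is achiral, acetylene is taken as commercial cylinder gas, and the oxime is drawn as its E isomer although either geometry should serve, since the two interconvert in hot base.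

**Step 1**
Reactants: 1 4-methoxybenzaldehyde; 2 tosylmethyl isocyanide (TosMIC)
Product: 4 5-(4-methoxyphenyl)oxazole, via trans-4-tosyl-2-oxazoline 3 (not isolated)
Conditions: K2CO3 (2 equiv), MeOH, reflux
Reagents that add atoms: none
Why: Van Leusen oxazole synthesis, in which the TosMIC anion adds to the aldehyde, the alkoxide closes onto the isocyanide carbon to give trans-oxazoline 3, and base-induced loss of p-toluenesulfinate aromatises it to the 5-aryloxazole, a routine transformation for electron-rich benzaldehydes.

**Step 2**
Reactants: 4 5-(4-methoxyphenyl)oxazole; 5 N-methoxy-N-methylacetamide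
Product: 7 1-[5-(4-methoxyphenyl)oxazol-2-yl]ethanone, via oxazol-2-ylmagnesium chloride 6 (not isolated)
Conditions: i-PrMgCl (1.2 equiv), THF, −15 °C to rt; then 5, rt; aq NH4Cl
Reagents that add atoms: none
Why: C2 magnesiation followed by Weinreb ketone synthesis, relying on the C2–H between O and N being the most acidic site, on the magnesiated oxazole 6 reacting through C2 rather than through the ring-opened isocyano enolate that troubles the lithium analogue, and on the chelated tetrahedral adduct of the Weinreb amide stopping the addition at the ketone.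

**Step 3**
Reactants: 7 1-[5-(4-methoxyphenyl)oxazol-2-yl]ethanone
Product: 8 (E)-1-[5-(4-methoxyphenyl)oxazol-2-yl]ethanone oxime
Conditions: NH2OH·HCl, NaOAc, EtOH/H2O, 70 °C
Reagents that add atoms: hydroxylamine hydrochloride, NO.Cl
Why: Standard oxime condensation of a methyl ketone under acetate buffering, expected to favour the E isomer with the hydroxyl anti to the larger oxazolyl group, although the geometry has no bearing on the next step.

**Step 4**
Reactants: 8 (E)-1-[5-(4-methoxyphenyl)oxazol-2-yl]ethanone oxime; 9 acetylene
Product: 12 5-(4-methoxyphenyl)-2-(1H-pyrrol-2-yl)oxazole, via O-vinyl oxime 10 (not isolated), via 4-iminobutanal 11 (not isolated)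
Conditions: HC≡CH (1 atm, slow stream), KOH (1 equiv), DMSO, 90–100 °C, stopped once 8 is consumed
Reagents that add atoms: none
Why: This is the Trofimov pyrrole synthesis, documented for aryl and hetaryl methyl ketoximes: in the KOH/DMSO superbase the oximate of 8 adds to acetylene to give O-vinyl oxime 10, which tautomerises through its methyl group to the N,O-divinylhydroxylamine. A [3,3] sigmatropic shift (a 3-aza-4-oxa-Cope rearrangement) then cleaves the weak N–O bond and forms the future pyrrole C3–C4 bond, delivering 4-iminobutanal 11. The imine nitrogen closes the ring onto the aldehyde carbon in a 5-exo-trig addition (N1–C5), and loss of water from the resulting 5-hydroxypyrroline aromatises it to pyrrole 12. No stereocentre is created, and the C=N geometry of 8 is irrelevant because the E and Z oximates interconvert in the hot base. Regiochemistry is fixed by the substrate, since the methyl group is the only enolisable position next to the oxime carbon and the oxazole carbon on the other side carries no hydrogen, so only the 2-(oxazol-2-yl)pyrrole can arise. The one selectivity to be enforced is NH-pyrrole over N-vinylpyrrole, which is addressed by atmospheric acetylene pressure, a temperature held near 95 °C and the low nucleophilicity of the oxazolyl-stabilised pyrrolide.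

**Step 5**
Reactants: 12 5-(4-methoxyphenyl)-2-(1H-pyrrol-2-yl)oxazole
Product: 13 4-chloro-5-(4-methoxyphenyl)-2-(3,4,5-trichloro-1H-pyrrol-2-yl)oxazole
Conditions: NCS (4.3 equiv, in portions), dry DMF, 0 °C to 45 °C, dark
Reagents that add atoms: N-chlorosuccinimide (NCS), O=C1CCC(=O)N1Cl
Why: Electrophilic aromatic chlorination, in which the three free pyrrole carbons are the most nucleophilic positions and oxazole C4 is an enol-ether β-carbon whose σ-complex is stabilised by O1 and by the para-methoxyphenyl group on C5, so that all four heteroaryl C–H bonds should react before the anisole ortho positions, which the azole substituent deactivates; exhaustive NCS chlorination of 2-arylpyrroles and C4 halogenation of 5-aryloxazoles are both established.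

**Step 6**
Reactants: 13 4-chloro-5-(4-methoxyphenyl)-2-(3,4,5-trichloro-1H-pyrrol-2-yl)oxazole
Product: 15 4-[4-chloro-2-(3,4,5-trichloro-1H-pyrrol-2-yl)oxazol-5-yl]phenol, via aryloxydibromoborane 14 (not isolated)
Conditions: BBr3 (4 equiv), CH2Cl2, −78 °C to rt; then H2O, 0 °C
Reagents that add atoms: none
Why: Lewis-acid cleavage of an aryl methyl ether, in which BBr3 coordinates the methoxy oxygen, bromide removes the methyl group by SN2 to give aryloxyborane 14, and aqueous work-up releases the phenol, while the aryl and heteroaryl C–Cl bonds and both azole rings are inert to the reagent.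

**Compound list**

1 | 4-methoxybenzaldehyde | COc1ccc(C=O)cc1 | starting material
2 | tosylmethyl isocyanide (TosMIC) | Cc1ccc(cc1)S(=O)(=O)C[N+]#[C-] | starting material
3 | trans-5-(4-methoxyphenyl)-4-tosyl-4,5-dihydrooxazole (racemic, one enantiomer drawn) | COc1ccc(cc1)[C@@H]1OC=N[C@H]1S(=O)(=O)c1ccc(C)cc1 | intermediate
4 | 5-(4-methoxyphenyl)oxazole | COc1ccc(cc1)-c1cnco1 | intermediate
5 | N-methoxy-N-methylacetamide | CON(C)C(C)=O | starting material
6 | [5-(4-methoxyphenyl)oxazol-2-yl]magnesium chloride | COc1ccc(cc1)-c1cnc([Mg]Cl)o1 | intermediate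
7 | 1-[5-(4-methoxyphenyl)oxazol-2-yl]ethanone | CC(=O)c1ncc(o1)-c1ccc(OC)cc1 | intermediate
8 | (E)-1-[5-(4-methoxyphenyl)oxazol-2-yl]ethanone oxime | C/C(=N\O)c1ncc(o1)-c1ccc(OC)cc1 | intermediate
9 | acetylene | C#C | starting material
10 | (E)-1-[5-(4-methoxyphenyl)oxazol-2-yl]ethanone O-vinyl oxime | C/C(=N\OC=C)c1ncc(o1)-c1ccc(OC)cc1 | intermediate
11 | 4-imino-4-[5-(4-methoxyphenyl)oxazol-2-yl]butanal | N=C(CCC=O)c1ncc(o1)-c1ccc(OC)cc1 | intermediate
12 | 5-(4-methoxyphenyl)-2-(1H-pyrrol-2-yl)oxazole | COc1ccc(cc1)-c1cnc(o1)-c1ccc[nH]1 | intermediate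
13 | 4-chloro-5-(4-methoxyphenyl)-2-(3,4,5-trichloro-1H-pyrrol-2-yl)oxazole | COc1ccc(cc1)-c1oc(nc1Cl)-c1[nH]c(Cl)c(Cl)c1Cl | intermediate
14 | dibromo{4-[4-chloro-2-(3,4,5-trichloro-1H-pyrrol-2-yl)oxazol-5-yl]phenoxy}borane | BrB(Br)Oc1ccc(cc1)-c1oc(nc1Cl)-c1[nH]c(Cl)c(Cl)c1Cl | intermediate
15 | 4-[4-chloro-2-(3,4,5-trichloro-1H-pyrrol-2-yl)oxazol-5-yl]phenol | Oc1ccc(cc1)-c1oc(nc1Cl)-c1[nH]c(Cl)c(Cl)c1Cl | target

**Step count and risks**

Total step count: 6. Longest linear sequence: 6 steps (1 to 15); the route is fully linear.

Steps most likely to fail: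

Step 4. The pyrrolide formed in the superbase may add to a second molecule of acetylene (N-vinylation). Alternatively, the oximate of the electron-poor oxazolyl ketone may be degraded by hydroxide attack on the oxazole before it is O-vinylated. The fallback sets out from 4 and comes back at 12, building the pyrrole–oxazole bond by cross-coupling instead of annulation. Oxazole 4 is magnesiated as in step 2 (through 6) and quenched with I2 to give 2-iodo-5-(4-methoxyphenyl)oxazole F1. Suzuki–Miyaura coupling of F1 with commercial [1-(tert-butoxycarbonyl)pyrrol-2-yl]boronic acid (Pd(PPh3)4, aq Na2CO3, DME, 80 °C) should give tert-butyl 2-[5-(4-methoxyphenyl)oxazol-2-yl]-1H-pyrrole-1-carboxylate F2. Removal of the Boc group with TFA in CH2Cl2 then gives 12.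

Step 5. The last and slowest heteroaryl chlorination may lag so far that chlorination ortho to the methoxy group, or oxidative breakdown of the pyrrole, competes. The fallback sets out from 12 and comes back at 15, exchanging the activating methyl ether for a deactivating ester before chlorination. Compound 12 is demethylated with NaSEt in DMF at 120 °C to 4-[2-(1H-pyrrol-2-yl)oxazol-5-yl]phenol F3, and O-acetylation (Ac2O, pyridine) gives 4-[2-(1H-pyrrol-2-yl)oxazol-5-yl]phenyl acetate F4. Chlorination with NCS in DMF then gives 4-[4-chloro-2-(3,4,5-trichloro-1H-pyrrol-2-yl)oxazol-5-yl]phenyl acetate F5, and methanolysis (K2CO3, MeOH, rt) releases 15.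

Step 2. The C2-metalated oxazole may equilibrate with its ring-opened isocyano enolate, so that acylation is incomplete or occurs at the wrong atom. The fallback sets out from 4 and comes back at 7, using a ring-locked anion and a lower oxidation level of the electrophile. BH3·THF converts 4 into the N-borane complex of 5-(4-methoxyphenyl)oxazole F6, which cannot ring-open. Treatment with n-BuLi in THF at −78 °C gives the C2-lithiated borane complex F7, and acetaldehyde adds to give the N-borane complex of 1-[5-(4-methoxyphenyl)oxazol-2-yl]ethanol F8. Warming in ethanol containing 5% acetic acid strips the borane to leave racemic 1-[5-(4-methoxyphenyl)oxazol-2-yl]ethanol F9, and oxidation with MnO2 in CH2Cl2 gives ketone 7.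

**Further compounds**

F1 | step 4 | 2-iodo-5-(4-methoxyphenyl)oxazole | COc1ccc(cc1)-c1cnc(I)o1
F2 | step 4 | tert-butyl 2-[5-(4-methoxyphenyl)oxazol-2-yl]-1H-pyrrole-1-carboxylate | COc1ccc(cc1)-c1cnc(o1)-c1cccn1C(=O)OC(C)(C)C
F3 | step 5 | 4-[2-(1H-pyrrol-2-yl)oxazol-5-yl]phenol | Oc1ccc(cc1)-c1cnc(o1)-c1ccc[nH]1
F4 | step 5 | 4-[2-(1H-pyrrol-2-yl)oxazol-5-yl]phenyl acetate | CC(=O)Oc1ccc(cc1)-c1cnc(o1)-c1ccc[nH]1
F5 | step 5 | 4-[4-chloro-2-(3,4,5-trichloro-1H-pyrrol-2-yl)oxazol-5-yl]phenyl acetate | CC(=O)Oc1ccc(cc1)-c1oc(nc1Cl)-c1[nH]c(Cl)c(Cl)c1Cl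
F6 | step 2 | 5-(4-methoxyphenyl)oxazole N-borane complex | COc1ccc(cc1)-c1c[n+]([BH3-])co1
F7 | step 2 | C2-lithiated 5-(4-methoxyphenyl)oxazole N-borane complex | COc1ccc(cc1)-c1c[n+]([BH3-])c([Li])o1
F8 | step 2 | 1-[5-(4-methoxyphenyl)oxazol-2-yl]ethanol N-borane complex (racemic) | CC(O)c1oc(c[n+]1[BH3-])-c1ccc(OC)cc1
F9 | step 2 | 1-[5-(4-methoxyphenyl)oxazol-2-yl]ethanol (racemic) | CC(O)c1ncc(o1)-c1ccc(OC)cc1
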